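Ring A, the dearomatised acylphloroglucinol ring, is read as a masked tetraketide: its ring carbonyl, acetyl-bearing carbon, bridge carbon and bridge-side enol carbon are a triacetic acid unit, while the quaternary carbon and the acetyl-side enol carbon are a methyl(geranyl)acetyl unit. The key step joins the two in one flask: a geometry-defined oxazolidinone enolate (from an ynamide by carbocupration–oxidation) is C-acylated by the lactone carbonyl of 4-methoxy-6-methyl-2-pyranone, giving the bond from the quaternary carbon to the bridge-side enol carbon; the released dienolate then closes onto the imide carbonyl, giving the bond from the acetyl-bearing carbon to the acetyl-side enol carbon and expelling the auxiliary. Rings B and C are attached afterwards through Mannich-type methylene bridges.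

Key step: step 6

Remark: the enolised triketone rings are drawn in one tautomer, and the descriptor at the quaternary carbon refers to the tautomer drawn.
Remark: acylation of enolate 14 is assumed to occur on the face anti to the benzyl group of the chelated oxazolidinone, which makes the (R)-auxiliary the one that leads to the target.

Step 1
Reactants: 1 benzene-1,3,5-triol (phloroglucinol); 2 butanoyl chloride
Product: 3 1-(2,4,6-trihydroxyphenyl)butan-1-one
Conditions: AlCl3, PhNO2/CH2Cl2, rt → 50 °C; aq. HCl
Reagents that add atoms: none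
Why: Friedel–Crafts acylation of the electron-rich triol should stop at the mono-ketone because the first acyl group deactivates the ring.

Step 2
Reactants: 3 1-(2,4,6-trihydroxyphenyl)butan-1-one (slight excess); 4 3-methylbut-2-enal
Product: 5 1-(5,7-dihydroxy-2,2-dimethyl-2H-chromen-8-yl)butan-1-one
Conditions: pyridine, 110 °C
Reagents that add atoms: none
Why: Knoevenagel condensation at a free ring carbon followed by oxa-6π electrocyclisation of the o-quinone methide (chromenylation) should close the pyran through an ortho-hydroxyl, one of which is always free of the hydrogen bond to the ketone, while the 6-butanoyl isomer closed through the para-hydroxyl is the expected by-product to be removed by chromatography.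

Step 3
Reactants: 5 1-(5,7-dihydroxy-2,2-dimethyl-2H-chromen-8-yl)butan-1-one; 3 1-(2,4,6-trihydroxyphenyl)butan-1-one
Product: 7 1-[3-[(8-butanoyl-5,7-dihydroxy-2,2-dimethyl-2H-chromen-6-yl)methyl]-2,4,6-trihydroxyphenyl]butan-1-one, via Mannich base 6 (not isolated)
Conditions: [Me2N=CH2]I (1.0 equiv), NaOAc, MeCN, rt; then 3 (3 equiv), 80 °C
Reagents that add atoms: N,N-dimethylmethyleneiminium iodide, C[N+](C)=C.[I-]
Why: Mannich aminomethylation at the only free ring carbon of 5, then thermal loss of dimethylamine to an o-quinone methide that a ring carbon of 3 captures by Friedel–Crafts-type conjugate addition, should give the mixed dimer, excess 3 suppressing double alkylation.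

Step 4
Reactants: 8 (2E)-1-chloro-3,7-dimethylocta-2,6-diene (geranyl chloride)
Product: 9 (4E)-5,9-dimethyldeca-4,8-dien-1-yne
Conditions: HC≡CMgBr, CuCl (10 mol%), THF, 0 → 50 °C
Reagents that add atoms: ethynylmagnesium bromide, C#C[Mg]Br
Why: Copper-catalysed SN2 coupling of an alkynyl Grignard reagent with a primary allylic chloride should give the skipped enyne with the (E)-alkene untouched.

Step 5
Reactants: 9 (4E)-5,9-dimethyldeca-4,8-dien-1-yne; 10 (4R)-4-benzyl-1,3-oxazolidin-2-one
Product: 11 (4R)-4-benzyl-3-[(4E)-5,9-dimethyldeca-4,8-dien-1-yn-1-yl]-1,3-oxazolidin-2-one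
Conditions: CuCl2 (20 mol%), Na2CO3, pyridine, O2 (1 atm), toluene, 70 °C, slow addition of 9 to 10 (5 equiv)
Reagents that add atoms: none
Why: Copper-catalysed aerobic oxidative N-alkynylation of the carbamate nitrogen by the terminal alkyne should give the ynamide, slow addition to excess 10 suppressing Glaser homocoupling and leaving the stereocentre of 10 untouched.

Step 6
Reactants: 11 (4R)-4-benzyl-3-[(4E)-5,9-dimethyldeca-4,8-dien-1-yn-1-yl]-1,3-oxazolidin-2-one; 12 4-methoxy-6-methyl-2H-pyran-2-one
Product: 16 (6S)-4-acetyl-6-[(2E)-3,7-dimethylocta-2,6-dien-1-yl]-5-hydroxy-3-methoxy-6-methylcyclohexa-2,4-dien-1-one, via alkenylcopper 13 (not isolated), via copper enolate 14 (not isolated), via ring-opened dienolate 15 (not isolated)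
Conditions: MeMgBr, CuBr·SMe2, Et2O, −40 → 0 °C; t-BuOOLi (from t-BuOOH, n-BuLi), THF, −78 °C; then 12, −78 °C → rt; aq. NH4Cl
Reagents that add atoms: methylmagnesium bromide, C[Mg]Br; tert-butyl hydroperoxide, CC(C)(C)OO
Why: Proposed new method: the carbamate carbonyl directs syn-carbocupration of 11 so that copper sits on the nitrogen-bearing carbon and the new methyl group cis to it (13), oxidation by the lithium peroxide with retention gives the tetrasubstituted enolate 14 of fixed geometry, its carbon attacks the lactone carbonyl of 12 (bond from the quaternary carbon to the bridge-side enol carbon), the pyranone opens to dienolate 15, and the former 5-position carbon of the pyranone attacks the imide carbonyl (bond from the acetyl-bearing carbon to the acetyl-side enol carbon) with loss of the oxazolidinone anion. The closest known reaction types are the carbocupration–oxidation–aldol sequence of ynamides that builds acyclic quaternary centres, enolate C-acylation by enol lactones, and the Claisen cyclisation of 3,5,7-triketo acid derivatives to acylphloroglucinols. Ring A closes by a 6-(enolexo)-exo-trig Claisen condensation, driven by formation of the enolised triketone anion. The quaternary stereocentre is set in the acylation: the enolate geometry is fixed by the syn-carbometalation, and in the metal chelate between enolate oxygen and carbamate carbonyl the benzyl group of the (R)-auxiliary shields one face, so that 12 adds to the other. The step needs attack at the lactone carbonyl instead of conjugate addition at the 4- or 6-position or deprotonation of the 6-methyl group of 12, which the hard and fully substituted enolate should secure because conjugate addition would join two fully substituted carbons and O-acylation is reversible. It also needs Claisen instead of aldol closure of 15, secured because the delocalised anion carries its charge at the former 5-position carbon and not on the terminal methyl group, by the activated imide held in reach for six-membered closure, and by the hindered ketone next to the quaternary carbon.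

Step 7
Reactants: 16 (6S)-4-acetyl-6-[(2E)-3,7-dimethylocta-2,6-dien-1-yl]-5-hydroxy-3-methoxy-6-methylcyclohexa-2,4-dien-1-one
Product: 17 (4R)-2-acetyl-4-[(2E)-3,7-dimethylocta-2,6-dien-1-yl]-3,5-dihydroxy-4-methylcyclohexa-2,5-dien-1-one
Conditions: NaOH (aq.), THF, 50 °C; then aq. HCl, 0 °C, pH 3
Reagents that add atoms: sodium hydroxide, [Na+].[OH-]
Why: Addition–elimination hydrolysis of the vinylogous methyl ester by hydroxide should free the enolised triketone without strong acid, which spares the geranyl alkenes, and the quaternary centre has no hydrogen and cannot epimerise.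

Step 8
Reactants: 17 (4R)-2-acetyl-4-[(2E)-3,7-dimethylocta-2,6-dien-1-yl]-3,5-dihydroxy-4-methylcyclohexa-2,5-dien-1-one; 7 1-[3-[(8-butanoyl-5,7-dihydroxy-2,2-dimethyl-2H-chromen-6-yl)methyl]-2,4,6-trihydroxyphenyl]butan-1-one
Product: 19 CNP0103039.1 [(4R)-2-acetyl-6-[[3-butanoyl-5-[(8-butanoyl-5,7-dihydroxy-2,2-dimethyl-2H-chromen-6-yl)methyl]-2,4,6-trihydroxyphenyl]methyl]-4-[(2E)-3,7-dimethylocta-2,6-dien-1-yl]-3,5-dihydroxy-4-methylcyclohexa-2,5-dien-1-one], via Mannich base 18 (not isolated)
Conditions: [Me2N=CH2]I (1.0 equiv), NaOAc, MeCN, 0 °C → rt; then 7 (1.0 equiv), 50 °C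
Reagents that add atoms: N,N-dimethylmethyleneiminium iodide, C[N+](C)=C.[I-]
Why: Mannich reaction at the only ring CH of 17 (the future bridge carbon of ring A), then β-elimination of dimethylamine, should give an exo-methylene trione that the last free ring carbon of 7 attacks in a Friedel–Crafts-type conjugate addition, the stereocentre taking no part.

Compound list
1 | benzene-1,3,5-triol (phloroglucinol) | Oc1cc(O)cc(O)c1 | starting material
2 | butanoyl chloride | CCCC(=O)Cl | starting material
3 | 1-(2,4,6-trihydroxyphenyl)butan-1-one | CCCC(=O)c1c(O)cc(O)cc1O | intermediate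
4 | 3-methylbut-2-enal | CC(C)=CC=O | starting material
5 | 1-(5,7-dihydroxy-2,2-dimethyl-2H-chromen-8-yl)butan-1-one | CCCC(=O)c1c(O)cc(O)c2C=CC(C)(C)Oc12 | intermediate
6 | 1-[6-[(dimethylamino)methyl]-5,7-dihydroxy-2,2-dimethyl-2H-chromen-8-yl]butan-1-one (Mannich base, not isolated) | CCCC(=O)c1c(O)c(CN(C)C)c(O)c2C=CC(C)(C)Oc12 | intermediate
7 | 1-[3-[(8-butanoyl-5,7-dihydroxy-2,2-dimethyl-2H-chromen-6-yl)methyl]-2,4,6-trihydroxyphenyl]butan-1-one | CCCC(=O)c1c(O)cc(O)c(Cc2c(O)c3c(c(C(=O)CCC)c2O)OC(C)(C)C=C3)c1O | intermediate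
8 | (2E)-1-chloro-3,7-dimethylocta-2,6-diene (geranyl chloride) | ClC/C=C(\C)CCC=C(C)C | starting material
9 | (4E)-5,9-dimethyldeca-4,8-dien-1-yne | C#CC/C=C(\C)CCC=C(C)C | intermediate
10 | (4R)-4-benzyl-1,3-oxazolidin-2-one | O=C1N[C@H](Cc2ccccc2)CO1 | starting material
11 | (4R)-4-benzyl-3-[(4E)-5,9-dimethyldeca-4,8-dien-1-yn-1-yl]-1,3-oxazolidin-2-one | O=C1OC[C@@H](Cc2ccccc2)N1C#CC/C=C(\C)CCC=C(C)C | intermediate
12 | 4-methoxy-6-methyl-2H-pyran-2-one | COC1=CC(=O)OC(C)=C1 | starting material
13 | (4R)-4-benzyl-3-[(1E,4E)-1-cuprio-2,5,9-trimethyldeca-1,4,8-trien-1-yl]-1,3-oxazolidin-2-one (copper cis to the 2-methyl group, not isolated) | O=C1OC[C@@H](Cc2ccccc2)N1/C([Cu])=C(/C)C/C=C(\C)CCC=C(C)C | intermediate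
14 | copper (E)-enolate of (4R)-4-benzyl-3-[(4E)-2,5,9-trimethyldeca-4,8-dienoyl]-1,3-oxazolidin-2-one (enolate oxygen cis to the 2-methyl group, not isolated) | O=C1OC[C@@H](Cc2ccccc2)N1/C(O[Cu])=C(/C)C/C=C(\C)CCC=C(C)C | intermediate
15 | lithium 6,7-enolate of (4R)-4-benzyl-3-[(2R,4E)-2-[(2E)-3,7-dimethylocta-2,6-dien-1-yl]-5-methoxy-2-methyl-3,7-dioxooct-4-enoyl]-1,3-oxazolidin-2-one (not isolated) | O=C1OC[C@@H](Cc2ccccc2)N1C(=O)[C@](C)(C/C=C(\C)CCC=C(C)C)C(=O)/C=C(OC)\C=C(\C)O[Li] | intermediate
16 | (6S)-4-acetyl-6-[(2E)-3,7-dimethylocta-2,6-dien-1-yl]-5-hydroxy-3-methoxy-6-methylcyclohexa-2,4-dien-1-one | CC(=O)C1=C(O)[C@](C)(C/C=C(\C)CCC=C(C)C)C(=O)C=C1OC | intermediate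
17 | (4R)-2-acetyl-4-[(2E)-3,7-dimethylocta-2,6-dien-1-yl]-3,5-dihydroxy-4-methylcyclohexa-2,5-dien-1-one | CC(=O)C1=C(O)[C@](C)(C/C=C(\C)CCC=C(C)C)C(O)=CC1=O | intermediate
18 | (4R)-2-acetyl-6-[(dimethylamino)methyl]-4-[(2E)-3,7-dimethylocta-2,6-dien-1-yl]-3,5-dihydroxy-4-methylcyclohexa-2,5-dien-1-one (Mannich base, not isolated) | CC(=O)C1=C(O)[C@](C)(C/C=C(\C)CCC=C(C)C)C(O)=C(CN(C)C)C1=O | intermediate
19 | CNP0103039.1, (4R)-2-acetyl-6-[[3-butanoyl-5-[(8-butanoyl-5,7-dihydroxy-2,2-dimethyl-2H-chromen-6-yl)methyl]-2,4,6-trihydroxyphenyl]methyl]-4-[(2E)-3,7-dimethylocta-2,6-dien-1-yl]-3,5-dihydroxy-4-methylcyclohexa-2,5-dien-1-one | CCCC(=O)c1c(O)c(CC2=C(O)[C@@](C)(C/C=C(\C)CCC=C(C)C)C(O)=C(C(C)=O)C2=O)c(O)c(Cc2c(O)c3c(c(C(=O)CCC)c2O)OC(C)(C)C=C3)c1O | target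

Total step count: 8.
Longest linear sequence: 5 steps (steps 4, 5, 6, 7 and 8, from 8 to 19).

Steps most likely to fail

1. Step 6 (Proposed new method). The hindered, fully substituted enolate may fail to add to the weakly electrophilic lactone carbonyl, or may deprotonate the 6-methyl group of 12 or add in a conjugate sense. Any loss of chelation would erode facial selectivity, and this passes directly into the enantiomeric purity because the auxiliary leaves in the same step. The fallback uses known chemistry and gives up the one-flask construction. It sets out from 8: alkylation of the sodium enolate of dimethyl 2-methylpropanedioate with 8 gives dimethyl 2-[(2E)-3,7-dimethylocta-2,6-dien-1-yl]-2-methylpropanedioate F1. The dianion of pentane-2,4-dione (NaH, then n-BuLi, THF) is acylated at its terminal carbon by F1, and Claisen closure of the central carbon onto the second ester (NaOMe, MeOH) gives racemic 2-acetyl-4-[(2E)-3,7-dimethylocta-2,6-dien-1-yl]-3,5-dihydroxy-4-methylcyclohexa-2,5-dien-1-one F2. Resolution, by crystallisation of the (S)-1-phenylethylammonium salt or chromatography on a chiral phase, sets aside (4S)-2-acetyl-4-[(2E)-3,7-dimethylocta-2,6-dien-1-yl]-3,5-dihydroxy-4-methylcyclohexa-2,5-dien-1-one F3 and comes back to the route at 17.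

2. Step 8. The exo-methylene trione may condense with itself, and the methylene bridges may exchange by retro-Friedel–Crafts cleavage, scrambling the trimer towards symmetrical dimers. The fallback reverses the roles of the partners. It sets out from 7, which is aminomethylated with [Me2N=CH2]I at its last free ring carbon to give 1-[3-[(8-butanoyl-5,7-dihydroxy-2,2-dimethyl-2H-chromen-6-yl)methyl]-5-[(dimethylamino)methyl]-2,4,6-trihydroxyphenyl]butan-1-one F4, which is isolated. Heating F4 with 17 (dioxane, 80 °C) generates the o-quinone methide of ring B, which the free ring CH carbon of 17 captures, and the route is rejoined at 19.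

3. Step 2. Ring closure through the para-hydroxyl would give the regioisomeric 6-butanoyl chromene, and a second chromenylation at the other free ring carbon may follow. The fallback blocks the para-oxygen. It sets out from 3: selective silylation of the para-hydroxyl, the only one not engaged with the ketone (i-Pr3SiCl, imidazole, DMF, 0 °C), gives 1-[2,6-dihydroxy-4-[tri(propan-2-yl)silyloxy]phenyl]butan-1-one F5. Chromenylation with 4 (pyridine, 110 °C) can then close only through an ortho-hydroxyl and gives 1-[7-hydroxy-2,2-dimethyl-5-[tri(propan-2-yl)silyloxy]-2H-chromen-8-yl]butan-1-one F6. Desilylation (Bu4NF, THF, 0 °C) comes back to the route at 5.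

Further compounds
F1 | step 6 | dimethyl 2-[(2E)-3,7-dimethylocta-2,6-dien-1-yl]-2-methylpropanedioate | COC(=O)C(C)(C/C=C(\C)CCC=C(C)C)C(=O)OC
F2 | step 6 | racemic 2-acetyl-4-[(2E)-3,7-dimethylocta-2,6-dien-1-yl]-3,5-dihydroxy-4-methylcyclohexa-2,5-dien-1-one | CC(=O)C1=C(O)C(C)(C/C=C(\C)CCC=C(C)C)C(O)=CC1=O
F3 | step 6 | (4S)-2-acetyl-4-[(2E)-3,7-dimethylocta-2,6-dien-1-yl]-3,5-dihydroxy-4-methylcyclohexa-2,5-dien-1-one | CC(=O)C1=C(O)[C@@](C)(C/C=C(\C)CCC=C(C)C)C(O)=CC1=O
F4 | step 8 | 1-[3-[(8-butanoyl-5,7-dihydroxy-2,2-dimethyl-2H-chromen-6-yl)methyl]-5-[(dimethylamino)methyl]-2,4,6-trihydroxyphenyl]butan-1-one | CCCC(=O)c1c(O)c(CN(C)C)c(O)c(Cc2c(O)c3c(c(C(=O)CCC)c2O)OC(C)(C)C=C3)c1O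
F5 | step 2 | 1-[2,6-dihydroxy-4-[tri(propan-2-yl)silyloxy]phenyl]butan-1-one | CCCC(=O)c1c(O)cc(O[Si](C(C)C)(C(C)C)C(C)C)cc1O
F6 | step 2 | 1-[7-hydroxy-2,2-dimethyl-5-[tri(propan-2-yl)silyloxy]-2H-chromen-8-yl]butan-1-one | CCCC(=O)c1c(O)cc(O[Si](C(C)C)(C(C)C)C(C)C)c2C=CC(C)(C)Oc12
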